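## Retrosynthetic overview

- Locants: unprimed for the β-carboline part (C1, N2, C3, C4, C4a, N9, C9a), primed for the methoxyindole part. The target is a propellane around the C4a–C9a bond. The strategy rests on its dihydrofuran ring (O–C5'–C4'–C9a–C4a): the ether oxygen and the fully substituted C9a sit on the neighbouring indole carbons C5' and C4', while C4a–O and C9a–N9 sit on neighbouring carboline carbons.
- Endgame disconnections: C3'–CH2NMe2 (Mannich reaction), then N2–CH3 and N1'–H (hydride reduction of a methyl carbamate and a Boc group).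
- Key disconnection: O–C5' and C4'–C9a together, back to a Boc-protected 7-methoxy-4,5-indolyne (from its 4-silyl 5-triflate) and the alkoxide of the (S)-4a-hydroxy-3H-indole made from N-carbomethoxytryptoline.
- Precursors: tryptoline is N2-acylated and hydroxylated enantioselectively at C4a. 3-Methoxy-4-nitrophenol is brominated before indole formation (bromine at the future C4'), then carried through Bartoli indolisation, N-Boc protection, retro-Brook silyl shift and triflation.
- Ring order: the carboline tricycle is bought, the indole pyrrole ring is made in the Bartoli step, and the dihydrofuran ring that completes the propellane is closed last, in the key step.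

Key step: step 9

Assumption: the (+)-enantiomer of (8,8-dichlorocamphorylsulfonyl)oxaziridine is taken to deliver oxygen to the face of C4a that gives the (S) alcohol; if the sense of induction is the opposite one, the (−)-reagent is used in the same step.

## Route

Step 1
Reactants: 1 tryptoline
Product: 2 methyl 1,3,4,9-tetrahydro-2H-pyrido[3,4-b]indole-2-carboxylate
Conditions: ClCO2Me, NaHCO3, CH2Cl2/H2O, 0 → 23 °C
Reagents that add atoms: methyl chloroformate, COC(=O)Cl
Why: Schotten–Baumann carbamate formation should occur only at the aliphatic secondary amine N2, which is far more nucleophilic than the indole nitrogen.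

Step 2
Reactants: 2 methyl 1,3,4,9-tetrahydro-2H-pyrido[3,4-b]indole-2-carboxylate
Product: 3 methyl (4aS)-4a-hydroxy-1,3,4,4a-tetrahydro-2H-pyrido[3,4-b]indole-2-carboxylate
Conditions: (+)-(8,8-dichlorocamphorylsulfonyl)oxaziridine (1.2 equiv), CH2Cl2, 0 → 23 °C; recrystallisation
Reagents that add atoms: (+)-(8,8-dichlorocamphorylsulfonyl)oxaziridine, CC1(C)[C@@H]2CC[C@]13CS(=O)(=O)N4O[C@@]34C2(Cl)Cl
Why: Asymmetric oxaziridine hydroxylation of a 2,3-disubstituted indole transfers electrophilic oxygen to the nucleophilic C4a and leaves the C9a=N9 imine; the camphor-derived reagent differentiates the two faces of C4a and so sets the (S) centre, and recrystallisation should raise the enantiomeric purity.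

Step 3
Reactants: 4 3-methoxy-4-nitrophenol
Product: 5 2-bromo-5-methoxy-4-nitrophenol
Conditions: NBS (1.0 equiv), MeCN, 0 → 23 °C
Reagents that add atoms: N-bromosuccinimide, O=C1CCC(=O)N1Br
Why: Electrophilic aromatic bromination should go to the carbon ortho to OH, para to OMe and meta to NO2, where all three groups direct and which is less hindered than the carbon between OH and OMe.

Step 4
Reactants: 5 2-bromo-5-methoxy-4-nitrophenol
Product: 6 (2-bromo-5-methoxy-4-nitrophenoxy)triisopropylsilane
Conditions: TIPSCl, imidazole, DMF, 23 °C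
Reagents that add atoms: triisopropylsilyl chloride, CC(C)[Si](Cl)(C(C)C)C(C)C
Why: O-silylation of the acidic nitrophenol gives a bulky silyl ether that removes the acidic proton and should withstand the Grignard reagent of the next step.

Step 5
Reactants: 6 (2-bromo-5-methoxy-4-nitrophenoxy)triisopropylsilane; 7 vinylmagnesium bromide
Product: 8 4-bromo-7-methoxy-5-(triisopropylsilyloxy)-1H-indole
Conditions: CH2=CHMgBr (3.5 equiv), THF, −45 °C; then aq. NH4Cl
Reagents that add atoms: vinylmagnesium bromide (compound 7), C=C[Mg]Br
Why: In the Bartoli indole synthesis the ortho methoxy group promotes the [3,3]-sigmatropic shift of the N-aryl-O-vinylhydroxylamine onto the only free ortho carbon, so that bromine ends at C4, the silyloxy group at C5 and the methoxy group at C7, and the aryl bromide is inert to the Grignard reagent at this temperature.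

Step 6
Reactants: 8 4-bromo-7-methoxy-5-(triisopropylsilyloxy)-1H-indole
Product: 9 tert-butyl 4-bromo-7-methoxy-5-(triisopropylsilyloxy)indole-1-carboxylate
Conditions: Boc2O, DMAP (cat.), MeCN, 23–40 °C
Reagents that add atoms: di-tert-butyl dicarbonate, CC(C)(C)OC(=O)OC(=O)OC(C)(C)C
Why: DMAP-catalysed N-acylation of the indole nitrogen removes the N–H acidity that would interfere with the aryne step and lowers the nucleophilicity of C3.

Step 7
Reactants: 9 tert-butyl 4-bromo-7-methoxy-5-(triisopropylsilyloxy)indole-1-carboxylate
Product: 10 tert-butyl 4-bromo-5-hydroxy-7-methoxyindole-1-carboxylate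
Conditions: Bu4NF, AcOH, THF, 0 °C
Reagents that add atoms: none
Why: Fluoride-mediated desilylation cleaves the phenolic Si–O bond rapidly, and the acetic acid buffer protonates the phenoxide at once so that the N-Boc group is not exposed to a basic medium.

Step 8
Reactants: 10 tert-butyl 4-bromo-5-hydroxy-7-methoxyindole-1-carboxylate
Product: 13 tert-butyl 7-methoxy-5-(trifluoromethylsulfonyloxy)-4-(trimethylsilyl)indole-1-carboxylate, via O-trimethylsilyl ether 11 (not isolated), via lithium 4-silylindol-5-olate 12 (not isolated)
Conditions: (Me3Si)2NH, THF, 65 °C, then evaporation; n-BuLi (1.05 equiv), THF, −100 °C; Tf2O, −100 → −78 °C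
Reagents that add atoms: hexamethyldisilazane, C[Si](C)(C)N[Si](C)(C)C; trifluoromethanesulfonic anhydride, O=S(=O)(OS(=O)(=O)C(F)(F)F)C(F)(F)F
Why: After O-silylation, bromine–lithium exchange at −100 °C should outrun attack of n-BuLi on the Boc carbonyl, the ortho-lithiated aryl silyl ether undergoes the 1,3 O-to-C silyl shift (retro-Brook rearrangement), and the lithium phenoxide is triflated in the same flask, the standard one-pot route to ortho-silylaryl triflates.

Step 9
Reactants: 3 methyl (4aS)-4a-hydroxy-1,3,4,4a-tetrahydro-2H-pyrido[3,4-b]indole-2-carboxylate; 13 tert-butyl 7-methoxy-5-(trifluoromethylsulfonyloxy)-4-(trimethylsilyl)indole-1-carboxylate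
Product: 16 (4aS,9aR)-pentacycle bearing N2-CO2Me and N1'-Boc with C3'–H, via potassium alkoxide 14 (not isolated), via 7-methoxy-4,5-indolyne 15 (not isolated)
Conditions: 3 (2.0 equiv), KH (2.0 equiv), THF, 0 °C; then 13 (1.0 equiv, slow addition), KF, 18-crown-6, THF, 0 → 23 °C; then H2O
Reagents that add atoms: none
Why: Proposed new method: fluoride removes the trimethylsilyl group of 13 and expels triflate to give indolyne 15, whose C5' terminus is attacked by the preformed alkoxide 14, and the resulting C4' aryl anion, held beside the imine by the new ether link and without a proton source in THF, should add to C9a=N9 to give the N9 anion, protonated on work-up. The closest known reaction type is the aryne annulation in which an oxygen or nitrogen nucleophile adds and the aryl anion is trapped by a tethered C=O or C=N, combined with the C5-selective nucleophilic additions to 4,5-indolynes. The dihydrofuran ring closes 5-exo-trig on the ketimine carbon. C4a keeps its (S) configuration because none of its bonds is broken, and C9a can only form with the aryl group cis to oxygen on the new five-membered ring, so its (R) configuration is relayed from C4a. The step needs attack by oxygen and not by the imine nitrogen, which the preformed alkoxide secures, and attack at C5' and not C4', which is secured by the distortion of the aryne by the C3a' ring fusion (C5', flanked only by C6'–H, is the more linear and electrophilic carbon) and by the bulk of the tertiary alkoxide, the remote C7' methoxy group exerting only a weak inductive counter-bias. Slow addition of 13 to an excess of alkoxide should keep the aryne from arylating the N9 anion of the product.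

Step 10
Reactants: 16 (4aS,9aR)-pentacycle bearing N2-CO2Me and N1'-Boc
Product: 17 (4aS,9aR)-pentacycle bearing N2-CH3 and N1'–H with C3'–H
Conditions: LiAlH4, THF, 65 °C; then H2O
Reagents that add atoms: none
Why: Hydride reduction converts the methyl carbamate into the N-methyl amine and cleaves the indole Boc group by attack on its carbonyl with loss of the indolide, without touching the ethers or the two quaternary stereocentres.

Step 11
Reactants: 17 (4aS,9aR)-pentacycle bearing N2-CH3 and N1'–H
Product: 18 target (CNP0318114.2)
Conditions: CH2O (37% aq.), Me2NH (40% aq.), AcOH, 0 → 23 °C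
Reagents that add atoms: formaldehyde, C=O; dimethylamine, CNC
Why: In the Mannich reaction the dimethyliminium ion should attack C3', the most nucleophilic carbon of the free indole, to give the gramine side chain, while any aminal formed at the hindered N9 reverts on work-up.

## Compound list

1 | tryptoline (2,3,4,9-tetrahydro-1H-pyrido[3,4-b]indole) | C1CNCc2[nH]c3ccccc3c12 | starting material
2 | methyl 1,3,4,9-tetrahydro-2H-pyrido[3,4-b]indole-2-carboxylate | COC(=O)N1CCc2c(C1)[nH]c1ccccc21 | intermediate
3 | methyl (4aS)-4a-hydroxy-1,3,4,4a-tetrahydro-2H-pyrido[3,4-b]indole-2-carboxylate | COC(=O)N1CC[C@]2(O)c3ccccc3N=C2C1 | intermediate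
4 | 3-methoxy-4-nitrophenol | COc1cc(O)ccc1[N+](=O)[O-] | starting material
5 | 2-bromo-5-methoxy-4-nitrophenol | COc1cc(O)c(Br)cc1[N+](=O)[O-] | intermediate
6 | (2-bromo-5-methoxy-4-nitrophenoxy)triisopropylsilane | COc1cc(O[Si](C(C)C)(C(C)C)C(C)C)c(Br)cc1[N+](=O)[O-] | intermediate
7 | vinylmagnesium bromide | C=C[Mg]Br | starting material
8 | 4-bromo-7-methoxy-5-(triisopropylsilyloxy)-1H-indole | COc1cc(O[Si](C(C)C)(C(C)C)C(C)C)c(Br)c2cc[nH]c12 | intermediate
9 | tert-butyl 4-bromo-7-methoxy-5-(triisopropylsilyloxy)indole-1-carboxylate | COc1cc(O[Si](C(C)C)(C(C)C)C(C)C)c(Br)c2ccn(C(=O)OC(C)(C)C)c12 | intermediate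
10 | tert-butyl 4-bromo-5-hydroxy-7-methoxyindole-1-carboxylate | COc1cc(O)c(Br)c2ccn(C(=O)OC(C)(C)C)c12 | intermediate
11 | tert-butyl 4-bromo-7-methoxy-5-(trimethylsilyloxy)indole-1-carboxylate (formed in the flask, not isolated) | COc1cc(O[Si](C)(C)C)c(Br)c2ccn(C(=O)OC(C)(C)C)c12 | intermediate
12 | lithium 1-(tert-butoxycarbonyl)-7-methoxy-4-(trimethylsilyl)indol-5-olate (formed in the flask, not isolated) | COc1cc([O-])c([Si](C)(C)C)c2ccn(C(=O)OC(C)(C)C)c12.[Li+] | intermediate
13 | tert-butyl 7-methoxy-5-(trifluoromethylsulfonyloxy)-4-(trimethylsilyl)indole-1-carboxylate | COc1cc(OS(=O)(=O)C(F)(F)F)c([Si](C)(C)C)c2ccn(C(=O)OC(C)(C)C)c12 | intermediate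
14 | potassium (4aS)-2-(methoxycarbonyl)-1,2,3,4-tetrahydro-4aH-pyrido[3,4-b]indol-4a-olate (formed in the flask, not isolated) | COC(=O)N1CC[C@]2([O-])c3ccccc3N=C2C1.[K+] | intermediate
15 | tert-butyl 7-methoxy-4,5-didehydroindole-1-carboxylate, the 4,5-indolyne (formed in the flask, not isolated) | COC1=CC#CC2=C1N(C(=O)OC(C)(C)C)C=C2 | intermediate
16 | (4aS,9aR)-pentacycle: dihydrofuran ring O–C5'–C4'–C9a–C4a fused to the N1'-Boc 7'-methoxyindole, the indoline and the N2-methoxycarbonyl piperidine, C3'–H | COc1cc2c(c3ccn(C(=O)OC(C)(C)C)c13)[C@@]13CN(C(=O)OC)CC[C@]1(O2)c1ccccc1N3 | intermediate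
17 | (4aS,9aR)-pentacycle with N2-CH3, N1'–H and C3'–H | COc1cc2c(c3cc[nH]c13)[C@@]13CN(C)CC[C@]1(O2)c1ccccc1N3 | intermediate
18 | CNP0318114.2, the (4aS,9aR)-pentacycle with N2-CH3, N1'–H and C3'–CH2N(CH3)2 | COc1cc2c(c3c(CN(C)C)c[nH]c13)[C@@]13CN(C)CC[C@]1(O2)c1ccccc1N3 | target

## Step count

Total: 11 steps. Longest linear sequence: 9 steps (4 → 5 → 6 → 8 → 9 → 10 → 13 → 16 → 17 → 18); the carboline branch (1 → 2 → 3) adds 2 steps and joins at step 9.

## Steps most likely to fail

**Step 9 (key step).** The C4' aryl anion may be protonated before it reaches the imine. The aryne may be taken up by the imine nitrogen or by the N9 anion of the product. The alkoxide may accept the Boc group of 13 or undergo a base-induced 1,2-shift to an indoxyl.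

Fallback, setting out from 3 and 13 and returning to the route at 17: the two bonds are made one after the other by known reactions.
- Neutral alcohol 3 and silyl triflate 13 with CsF in MeCN at 23 °C should give, by O–H insertion of the aryne (C5' attack, then protonation of C4' by the medium), the aryl ether methyl (4aS)-4a-{[1-(tert-butoxycarbonyl)-7-methoxyindol-5-yl]oxy}-1,3,4,4a-tetrahydro-2H-pyrido[3,4-b]indole-2-carboxylate F1.
- Anhydrous CF3CO2H in CH2Cl2 (0 → 23 °C) then protonates N9. The electron-rich C4' (ortho to the ether oxygen, para to the methoxy group) should attack the 3H-indolium carbon C9a in an intramolecular aza-Friedel–Crafts reaction, the same closure as the acid cyclisation of α-aryloxy ketones to benzofurans. The Boc group is lost, giving the (4aS,9aR)-pentacyclic methyl carbamate with free N1'–H F2. C4a is untouched and the closure can only be cis, so the configuration is kept.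
- LiAlH4 in THF reduces F2 to 17.

**Step 2.** Facial selectivity of the oxygen transfer to this N-acyl tetrahydro-β-carboline may be poor, or its sense may not be the assumed one.

Fallback, setting out from 2 and returning at 3: dimethyldioxirane in acetone at −78 °C hydroxylates C4a without stereocontrol to give racemic methyl 4a-hydroxy-1,3,4,4a-tetrahydro-2H-pyrido[3,4-b]indole-2-carboxylate F3. Preparative chromatography on a chiral stationary phase separates 3 from methyl (4aR)-4a-hydroxy-1,3,4,4a-tetrahydro-2H-pyrido[3,4-b]indole-2-carboxylate F4, which is discarded.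

**Step 8.** n-BuLi may attack the Boc carbonyl or deprotonate C2 in competition with bromine–lithium exchange, so that the silyl shift is incomplete.

Fallback, setting out from 8 and returning at 13: the organolithium chemistry is done before the Boc group is introduced.
- Bu4NF in THF at 0 °C frees 4-bromo-7-methoxy-1H-indol-5-ol F5.
- (Me3Si)2NH gives 4-bromo-7-methoxy-5-(trimethylsilyloxy)-1H-indole F6.
- t-BuLi (3.1 equiv, THF, −78 °C) deprotonates N1, exchanges the bromine and triggers the retro-Brook shift; aqueous NH4Cl then gives 7-methoxy-4-(trimethylsilyl)-1H-indol-5-ol F7.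
- PhNTf2 and Et3N in CH2Cl2 triflate only the phenol, giving 7-methoxy-4-(trimethylsilyl)-1H-indol-5-yl trifluoromethanesulfonate F8.
- Boc2O with catalytic DMAP gives 13.

## Further compounds

F1 | step 9 | methyl (4aS)-4a-{[1-(tert-butoxycarbonyl)-7-methoxyindol-5-yl]oxy}-1,3,4,4a-tetrahydro-2H-pyrido[3,4-b]indole-2-carboxylate | COC(=O)N1CC[C@]2(Oc3cc(OC)c4n(C(=O)OC(C)(C)C)ccc4c3)c3ccccc3N=C2C1
F2 | step 9 | (4aS,9aR)-pentacyclic methyl carbamate with free N1'–H and C3'–H | COc1cc2c(c3cc[nH]c13)[C@@]13CN(C(=O)OC)CC[C@]1(O2)c1ccccc1N3
F3 | step 2 | racemic methyl 4a-hydroxy-1,3,4,4a-tetrahydro-2H-pyrido[3,4-b]indole-2-carboxylate | COC(=O)N1CCC2(O)c3ccccc3N=C2C1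
F4 | step 2 | methyl (4aR)-4a-hydroxy-1,3,4,4a-tetrahydro-2H-pyrido[3,4-b]indole-2-carboxylate | COC(=O)N1CC[C@@]2(O)c3ccccc3N=C2C1
F5 | step 8 | 4-bromo-7-methoxy-1H-indol-5-ol | COc1cc(O)c(Br)c2cc[nH]c12
F6 | step 8 | 4-bromo-7-methoxy-5-(trimethylsilyloxy)-1H-indole | COc1cc(O[Si](C)(C)C)c(Br)c2cc[nH]c12
F7 | step 8 | 7-methoxy-4-(trimethylsilyl)-1H-indol-5-ol | COc1cc(O)c([Si](C)(C)C)c2cc[nH]c12
F8 | step 8 | 7-methoxy-4-(trimethylsilyl)-1H-indol-5-yl trifluoromethanesulfonate | COc1cc(OS(=O)(=O)C(F)(F)F)c([Si](C)(C)C)c2cc[nH]c12
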